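**Retrosynthetic overview**

- The strategy rests on C4: a carbonyl carbon bonded only to the fully substituted ring A carbon C4a and to C3, which together with C2 can come from an arylacetylene. C4 is therefore taken from carbon monoxide.
- O1–C2 is cut first (oxa-Michael addition of the C8a phenol to an ynone). C4a–C4 and C4–C3 are then cut together, giving ring A iodide 7, ring B alkyne 10 and CO.
- Ring A: 2,6-dimethoxybenzoquinone is reduced and dibenzylated, brominated and methoxylated (this installs the C8 methoxy), then iodinated at the last C–H (the future C4a). Ring B: 2-hydroxy-6-methoxybenzaldehyde is benzylated and homologated by one carbon.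
- Rings A and B are bought as arenes. Ring C is the only ring made, by 6-endo closure after the key step; hydrogenolysis of two benzyl ethers ends the route.

Key step: step 8

Remark on the chemistry: ring A is entered from commercial 2,6-dimethoxy-1,4-benzoquinone, whose two oxygens are already para, rather than from 3,4,5-trimethoxyphenol, which offers no short way to the para-dioxygenated pattern. Benzyl bromide and carbon monoxide are numbered as reactants. Step 2 consumes two equivalents of benzyl bromide, one entered as reactant 3 and the second on the reagent line.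

**Route**

Step 1
Reactants: 1 2,6-dimethoxy-1,4-benzoquinone
Product: 2 2,6-dimethoxybenzene-1,4-diol
Conditions: Na2S2O4, EtOAc/H2O, rt
Reagents that add atoms: none
Why: Dithionite reduction of a quinone to its hydroquinone is fast in a two-phase system and leaves the methyl ethers alone.

Step 2
Reactants: 2 2,6-dimethoxybenzene-1,4-diol; 3 benzyl bromide
Product: 4 2,5-bis(benzyloxy)-1,3-dimethoxybenzene
Conditions: BnBr (2.4 equiv in all), K2CO3 (3 equiv), DMF, 60 °C, Ar
Reagents that add atoms: benzyl bromide (second equivalent), BrCc1ccccc1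
Why: Twofold Williamson etherification, each phenoxide taking up one benzyl group from one equivalent of benzyl bromide; the two oxygens need no differentiation here because the later carbonyl group distinguishes the C8a ether from the C6 ether.

Step 3
Reactants: 4 2,5-bis(benzyloxy)-1,3-dimethoxybenzene
Product: 5 1,4-bis(benzyloxy)-2-bromo-3,5-dimethoxybenzene
Conditions: NBS (1.0 equiv), MeCN, 0 °C, dark
Reagents that add atoms: N-bromosuccinimide, O=C1CCC(=O)N1Br
Why: Electrophilic aromatic bromination; the two ring C–H positions of 4 are equivalent by symmetry and each is ortho to a benzyloxy and a methoxy group and para to the other methoxy group, so one equivalent should give a single monobromide.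

Step 4
Reactants: 5 1,4-bis(benzyloxy)-2-bromo-3,5-dimethoxybenzene
Product: 6 1,4-bis(benzyloxy)-2,3,5-trimethoxybenzene
Conditions: NaOMe, CuI (20 mol %), MeOH/DMF, 110 °C
Reagents that add atoms: sodium methoxide, C[O-].[Na+]
Why: Copper-catalysed Ullmann-type methoxylation of an aryl bromide, the usual way to raise a bromo-polyalkoxybenzene to the next methoxy arene; benzyl and methyl ethers are inert to methoxide.

Step 5
Reactants: 6 1,4-bis(benzyloxy)-2,3,5-trimethoxybenzene
Product: 7 1,4-bis(benzyloxy)-2-iodo-3,5,6-trimethoxybenzene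
Conditions: NIS, TFA (cat.), MeCN, 0 °C to rt
Reagents that add atoms: N-iodosuccinimide, O=C1CCC(=O)N1I
Why: Electrophilic aromatic iodination of a pentaalkoxybenzene; 6 has a single ring C–H, flanked by benzyloxy and methoxy groups, so the site of iodine (the future C4a) is fixed by the substrate.

Step 6
Reactants: 8 2-hydroxy-6-methoxybenzaldehyde; 3 benzyl bromide
Product: 9 2-(benzyloxy)-6-methoxybenzaldehyde
Conditions: K2CO3, DMF, 50 °C
Reagents that add atoms: none
Why: Williamson etherification of the hydrogen-bonded phenol, which is fully ionised by carbonate in DMF.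

Step 7
Reactants: 9 2-(benzyloxy)-6-methoxybenzaldehyde
Product: 10 1-(benzyloxy)-2-ethynyl-3-methoxybenzene
Conditions: dimethyl (1-diazo-2-oxopropyl)phosphonate, K2CO3, MeOH, 0 °C to rt
Reagents that add atoms: dimethyl (1-diazo-2-oxopropyl)phosphonate (Ohira–Bestmann reagent), COP(=O)(OC)C(=[N+]=[N-])C(C)=O
Why: Seyferth–Gilbert homologation in the Ohira–Bestmann variant; the non-enolisable aldehyde is olefinated by the diazomethylphosphonate anion, and loss of N2 with a 1,2-hydrogen shift gives the terminal alkyne under conditions that spare both ethers.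

Step 8
Reactants: 7 1,4-bis(benzyloxy)-2-iodo-3,5,6-trimethoxybenzene; 10 1-(benzyloxy)-2-ethynyl-3-methoxybenzene; 11 carbon monoxide
Product: 12 1-[2,5-bis(benzyloxy)-3,4,6-trimethoxyphenyl]-3-[2-(benzyloxy)-6-methoxyphenyl]prop-2-yn-1-one
Conditions: PdCl2(PPh3)2 (5 mol %), Et3N, THF, CO (10 bar), 70 °C
Reagents that add atoms: none
Why: Zerovalent palladium, formed in situ from PdCl2(PPh3)2 under CO and Et3N, inserts into the C4a–I bond of 7, and CO then migrates into the aryl–Pd bond, which should be quick because acyl formation relieves the crowding by the two ortho alkoxy groups. The aroylpalladium iodide binds alkyne 10, Et3N removes the acetylenic proton and reductive elimination releases ynone 12, so C4a–C4 and C4–C3 are made in one operation with C4 coming from CO. The closest known reaction is the copper-free carbonylative Sonogashira coupling of aryl iodides with terminal arylacetylenes to diaryl ynones. No ring closes and no stereocentre is formed; the oxygens on C8a and C2' that could attack the triple bond are both benzyl ethers. The selectivity needed is CO insertion before alkynyl transfer (ynone, not diarylacetylene) and cross-coupling rather than alkyne dimerisation; the absence of copper keeps the acetylide concentration low, CO pressure saturates the arylpalladium, and the flanking ethers should slow direct alkynylation more than CO insertion. The position of C4 on ring A needs no control, since 7 carries its only halogen on what was the only C–H.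

Step 9
Reactants: 12 1-[2,5-bis(benzyloxy)-3,4,6-trimethoxyphenyl]-3-[2-(benzyloxy)-6-methoxyphenyl]prop-2-yn-1-one
Product: 13 1-[5-(benzyloxy)-2-hydroxy-3,4,6-trimethoxyphenyl]-3-[2-(benzyloxy)-6-methoxyphenyl]prop-2-yn-1-one
Conditions: MgBr2·OEt2 (3 equiv), toluene/Et2O, rt to 50 °C; aq HCl
Reagents that add atoms: none
Why: Chelation-controlled Lewis acid debenzylation; magnesium bridges the carbonyl oxygen and the ortho ether oxygen on C8a and bromide removes that benzyl group as benzyl bromide, while the ortho methyl ether on C5 is a much poorer alkyl donor and the two remote benzyl ethers cannot chelate.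

Step 10
Reactants: 13 1-[5-(benzyloxy)-2-hydroxy-3,4,6-trimethoxyphenyl]-3-[2-(benzyloxy)-6-methoxyphenyl]prop-2-yn-1-one
Product: 14 6-(benzyloxy)-2-[2-(benzyloxy)-6-methoxyphenyl]-5,7,8-trimethoxy-4H-chromen-4-one
Conditions: K2CO3, acetone, reflux
Reagents that add atoms: none
Why: Base-mediated intramolecular oxa-Michael addition; the C8a phenoxide attacks the ynone β-carbon (C2) in a 6-endo-dig closure, the mode favoured for o-hydroxyaryl ynones in aprotic medium, and protonation at C3 gives the chromone.

Step 11
Reactants: 14 6-(benzyloxy)-2-[2-(benzyloxy)-6-methoxyphenyl]-5,7,8-trimethoxy-4H-chromen-4-one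
Product: 15 6,2'-dihydroxy-5,7,8,6'-tetramethoxyflavone
Conditions: H2 (1 atm), Pd/C, EtOAc/MeOH, rt
Reagents that add atoms: none
Why: Catalytic hydrogenolysis cleaves both aryl benzyl ethers; the methyl ethers and the chromone C2=C3 bond should survive at atmospheric pressure and room temperature.

**Compound list**

1 | 2,6-dimethoxy-1,4-benzoquinone | COC1=CC(=O)C=C(OC)C1=O | starting material
2 | 2,6-dimethoxybenzene-1,4-diol | COc1cc(O)cc(OC)c1O | intermediate
3 | benzyl bromide | BrCc1ccccc1 | starting material
4 | 2,5-bis(benzyloxy)-1,3-dimethoxybenzene | COc1cc(OCc2ccccc2)cc(OC)c1OCc1ccccc1 | intermediate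
5 | 1,4-bis(benzyloxy)-2-bromo-3,5-dimethoxybenzene | COc1cc(OCc2ccccc2)c(Br)c(OC)c1OCc1ccccc1 | intermediate
6 | 1,4-bis(benzyloxy)-2,3,5-trimethoxybenzene | COc1cc(OCc2ccccc2)c(OC)c(OC)c1OCc1ccccc1 | intermediate
7 | 1,4-bis(benzyloxy)-2-iodo-3,5,6-trimethoxybenzene | COc1c(I)c(OCc2ccccc2)c(OC)c(OC)c1OCc1ccccc1 | intermediate
8 | 2-hydroxy-6-methoxybenzaldehyde | COc1cccc(O)c1C=O | starting material
9 | 2-(benzyloxy)-6-methoxybenzaldehyde | COc1cccc(OCc2ccccc2)c1C=O | intermediate
10 | 1-(benzyloxy)-2-ethynyl-3-methoxybenzene | C#Cc1c(OC)cccc1OCc1ccccc1 | intermediate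
11 | carbon monoxide | [C-]#[O+] | starting material
12 | 1-[2,5-bis(benzyloxy)-3,4,6-trimethoxyphenyl]-3-[2-(benzyloxy)-6-methoxyphenyl]prop-2-yn-1-one | COc1c(C(=O)C#Cc2c(OC)cccc2OCc2ccccc2)c(OCc2ccccc2)c(OC)c(OC)c1OCc1ccccc1 | intermediate
13 | 1-[5-(benzyloxy)-2-hydroxy-3,4,6-trimethoxyphenyl]-3-[2-(benzyloxy)-6-methoxyphenyl]prop-2-yn-1-one | COc1c(C(=O)C#Cc2c(OC)cccc2OCc2ccccc2)c(O)c(OC)c(OC)c1OCc1ccccc1 | intermediate
14 | 6-(benzyloxy)-2-[2-(benzyloxy)-6-methoxyphenyl]-5,7,8-trimethoxy-4H-chromen-4-one | COc1cccc(OCc2ccccc2)c1-c1cc(=O)c2c(OC)c(OCc3ccccc3)c(OC)c(OC)c2o1 | intermediate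
15 | 6,2'-dihydroxy-5,7,8,6'-tetramethoxyflavone | COc1cccc(O)c1-c1cc(=O)c2c(OC)c(O)c(OC)c(OC)c2o1 | target

**Step count**

Total: 11 steps. Longest linear sequence: 9 steps (steps 1–5 and 8–11, from 1). The ring B branch (steps 6 and 7) joins at step 8.

**Steps most likely to fail**

1. Step 8. Oxidative addition into the crowded, electron-rich C–I bond may be slow enough for the catalyst to decay, and alkynyl transfer may overtake CO insertion, giving direct coupling or alkyne dimerisation. Fallback, from 7 back to 12, builds the same two bonds one at a time with C4 coming from DMF. Iodine–magnesium exchange on 7 with i-PrMgCl·LiCl in THF at −20 °C and a DMF quench should give 2,5-bis(benzyloxy)-3,4,6-trimethoxybenzaldehyde F1. Addition of the lithium acetylide of 10 (n-BuLi, THF, −78 °C) should give racemic 1-[2,5-bis(benzyloxy)-3,4,6-trimethoxyphenyl]-3-[2-(benzyloxy)-6-methoxyphenyl]prop-2-yn-1-ol F2. Oxidation with MnO2 in CH2Cl2 would return the route to 12.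

2. Step 9. Bromide may add across the ynone, chelation to the twisted diaryl-type carbonyl may be sluggish, or the C5 methyl ether may be cleaved alongside the C8a benzyl ether. Fallback, from 12 to 15, masks the triple bond and removes all benzyl groups together, so no selective Lewis acid cleavage is needed. Conjugate addition of pyrrolidine to 12 in EtOH at rt should give (E)-1-[2,5-bis(benzyloxy)-3,4,6-trimethoxyphenyl]-3-[2-(benzyloxy)-6-methoxyphenyl]-3-(pyrrolidin-1-yl)prop-2-en-1-one F3, a vinylogous amide expected to resist hydrogenation. Hydrogenolysis (H2, Pd/C, EtOAc/MeOH) should give (E)-1-(2,5-dihydroxy-3,4,6-trimethoxyphenyl)-3-(2-hydroxy-6-methoxyphenyl)-3-(pyrrolidin-1-yl)prop-2-en-1-one F4, not isolated. Acidification with HCl in MeOH under argon and gentle warming should close ring C by addition–elimination of the C8a hydroxyl with loss of pyrrolidine, giving target 15 directly. The C2' hydroxyl could only form a four-membered ring at that carbon.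

3. Step 10. The di-ortho-substituted ring B crowds the β-carbon, so 5-exo closure at the α-carbon (aurone) may compete with the 6-endo mode. Fallback, from 13 to 14: pyrrolidine in EtOH should add to the ynone to give (E)-1-[5-(benzyloxy)-2-hydroxy-3,4,6-trimethoxyphenyl]-3-[2-(benzyloxy)-6-methoxyphenyl]-3-(pyrrolidin-1-yl)prop-2-en-1-one F5. The amine-bearing carbon is then the only electrophilic site, and warming in AcOH should give 14 by addition–elimination, which can only form the six-membered ring.

**Further compounds**

F1 | step 8 | 2,5-bis(benzyloxy)-3,4,6-trimethoxybenzaldehyde | COc1c(C=O)c(OCc2ccccc2)c(OC)c(OC)c1OCc1ccccc1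
F2 | step 8 | 1-[2,5-bis(benzyloxy)-3,4,6-trimethoxyphenyl]-3-[2-(benzyloxy)-6-methoxyphenyl]prop-2-yn-1-ol (racemic) | COc1c(C(O)C#Cc2c(OC)cccc2OCc2ccccc2)c(OCc2ccccc2)c(OC)c(OC)c1OCc1ccccc1
F3 | step 9 | (E)-1-[2,5-bis(benzyloxy)-3,4,6-trimethoxyphenyl]-3-[2-(benzyloxy)-6-methoxyphenyl]-3-(pyrrolidin-1-yl)prop-2-en-1-one | COc1c(C(=O)/C=C(/N2CCCC2)c2c(OC)cccc2OCc2ccccc2)c(OCc2ccccc2)c(OC)c(OC)c1OCc1ccccc1
F4 | step 9 | (E)-1-(2,5-dihydroxy-3,4,6-trimethoxyphenyl)-3-(2-hydroxy-6-methoxyphenyl)-3-(pyrrolidin-1-yl)prop-2-en-1-one | COc1c(C(=O)/C=C(/N2CCCC2)c2c(OC)cccc2O)c(O)c(OC)c(OC)c1O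
F5 | step 10 | (E)-1-[5-(benzyloxy)-2-hydroxy-3,4,6-trimethoxyphenyl]-3-[2-(benzyloxy)-6-methoxyphenyl]-3-(pyrrolidin-1-yl)prop-2-en-1-one | COc1c(C(=O)/C=C(/N2CCCC2)c2c(OC)cccc2OCc2ccccc2)c(O)c(OC)c(OC)c1OCc1ccccc1
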